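**Retrosynthetic overview**
1. Target 7 ⇐ 6: the deoxybenzoin is the alkaline ring-opening product of a 5-methoxy linear pyranoisoflavone. C2 of the pyranone leaves as formate and the pyranone oxygen becomes the free chelated OH, which is what tells the two ortho oxygens apart.
2. 6 ⇐ 5: O-methylation of the one remaining (chelated) 5-OH.
3. 5 ⇐ 1 + 2: the dimethylpyran is built on biochanin A as the plant builds it: C6-prenylation by a dimethylallyl cation, then dehydrogenative closure (hydride abstraction, ortho-quinone methide, oxa-6π) onto O7.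
4. Ring order: the anisyl ring, ring A and the pyranone arrive with biochanin A; the 2,2-dimethyl-2H-pyran is the only ring formed (step 1); the pyranone is opened in step 3.

Assumption: the target has no stereocentre and no stereogenic double bond, so it is achiral and nothing has to be set; biochanin A is taken as a cheap commercial starting material.

**Route**

Step 1
Reactants: 1 biochanin A (5,7-dihydroxy-3-(4-methoxyphenyl)-4H-chromen-4-one); 2 2-methylbut-3-en-2-ol
Product: 5 4′-O-methylalpinumisoflavone (5-hydroxy-7-(4-methoxyphenyl)-2,2-dimethyl-2H,6H-pyrano[3,2-g]chromen-6-one), via 6-prenylbiochanin A 3 (not isolated), via ortho-quinone methide 4 (not isolated)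
Conditions: 2 (1.5 equiv), BF3·OEt2 (0.5 equiv, catalyst), dioxane, rt, 6 h; aq. NaHCO3 wash, solvent switch, no purification; then DDQ (1.1 equiv on 3), toluene, 80 °C, 1 h; chromatography
Reagents that add atoms: none
Why: Friedel–Crafts prenylation by the dimethylallyl cation (a prenyl diphosphate surrogate) goes mainly to C6, the ring carbon flanked by both free hydroxyls, and DDQ cyclodehydrogenation then removes benzylic hydride from 3 to give ortho-quinone methide 4, which closes by oxa-6π electrocyclisation onto the 7-oxygen because the 5-hydroxyl stays hydrogen-bonded to the C4 carbonyl; no stereocentre is formed.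

Step 2
Reactants: 5 4′-O-methylalpinumisoflavone
Product: 6 4′,5-di-O-methylalpinumisoflavone (5-methoxy-7-(4-methoxyphenyl)-2,2-dimethyl-2H,6H-pyrano[3,2-g]chromen-6-one)
Conditions: MeI (5 equiv), K2CO3 (5 equiv), acetone, reflux, 24–36 h
Reagents that add atoms: iodomethane, CI
Why: Williamson ether synthesis: the chelated 5-hydroxyl is the only acidic site left and, although slow, it is methylated by excess iodomethane over K2CO3, while the chromene, the pyranone and the aryl ethers are inert to anhydrous carbonate.

Step 3
Reactants: 6 4′,5-di-O-methylalpinumisoflavone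
Product: 7 1-(7-hydroxy-5-methoxy-2,2-dimethyl-2H-chromen-6-yl)-2-(4-methoxyphenyl)ethan-1-one (target)
Conditions: KOH (10% aq.), EtOH, reflux, 1–2 h, N2; then 1 M HCl, 0 °C, to pH 3
Reagents that add atoms: none
Why: Hydroxide adds to C2 of the non-phenolic isoflavone (oxa-Michael addition), the pyranone opens by retro-oxa-Michael reaction to the α-formyl deoxybenzoin, and retro-Claisen deformylation expels formate, so the former ring oxygen becomes the free chelated hydroxyl while the methylated oxygen stays next to the chromene carbon; the chromene and the ethers are base-stable and no stereocentre is involved.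

**Compound list**
1 | biochanin A; 5,7-dihydroxy-3-(4-methoxyphenyl)-4H-chromen-4-one | COc1ccc(cc1)C1=COc2cc(O)cc(O)c2C1=O | starting material
2 | 2-methylbut-3-en-2-ol | CC(C)(O)C=C | starting material
3 | 6-prenylbiochanin A; 5,7-dihydroxy-3-(4-methoxyphenyl)-6-(3-methylbut-2-en-1-yl)-4H-chromen-4-one | COc1ccc(cc1)C1=COc2cc(O)c(CC=C(C)C)c(O)c2C1=O | intermediate
4 | ortho-quinone methide; 5-hydroxy-3-(4-methoxyphenyl)-6-(3-methylbut-2-en-1-ylidene)-4H-chromene-4,7(6H)-dione, side chain on the side of the C7 carbonyl | O=C1C=C2OC=C(c3ccc(OC)cc3)C(=O)C2=C(O)/C1=C/C=C(C)C | intermediate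
5 | 4′-O-methylalpinumisoflavone; 5-hydroxy-7-(4-methoxyphenyl)-2,2-dimethyl-2H,6H-pyrano[3,2-g]chromen-6-one | COc1ccc(cc1)C1=COc2cc3OC(C)(C)C=Cc3c(O)c2C1=O | intermediate
6 | 4′,5-di-O-methylalpinumisoflavone; 5-methoxy-7-(4-methoxyphenyl)-2,2-dimethyl-2H,6H-pyrano[3,2-g]chromen-6-one | COc1ccc(cc1)C1=COc2cc3OC(C)(C)C=Cc3c(OC)c2C1=O | intermediate
7 | 1-(7-hydroxy-5-methoxy-2,2-dimethyl-2H-chromen-6-yl)-2-(4-methoxyphenyl)ethan-1-one (achiral) | COc1ccc(CC(=O)c2c(O)cc3c(c2OC)C=CC(C)(C)O3)cc1 | target

**Totals**
Total step count: 3. Longest linear sequence: 3.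

**Steps most likely to fail, with fallbacks**

Step 1 is the weakest. Attack at C8 gives the angular pyran isomer, bis-prenylation competes, and conversion is modest; expect roughly 15–25% of 5 after separation, with recovered 1 recycled. The fallback sets out from 1. Iodination with benzyltrimethylammonium dichloroiodate (BnNMe3 ICl2), CaCO3, CH2Cl2–MeOH, rt (a reagent reported to iodinate 5,7-dioxygenated chromones at C6) gives 6-iodobiochanin A F1. Its regiochemistry is proven by HMBC from the chelated 5-OH proton. Stille coupling of F1 with tributyl(3-methylbut-2-en-1-yl)stannane, Pd(PPh3)4, DMF, 90 °C then fixes the prenyl group at C6. This comes back to the route at 3, now isolated, which is cyclised with DDQ exactly as in the second half of step 1.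

Step 2 may stall because the 5-OH is both chelated and flanked by the chromene carbon. The fallback sets out from 5 and makes the aryl–OMe bond from the other side. Tf2O, pyridine, CH2Cl2, 0 °C gives 7-(4-methoxyphenyl)-2,2-dimethyl-6-oxo-2H,6H-pyrano[3,2-g]chromen-5-yl trifluoromethanesulfonate F2. Palladium-catalysed C–O coupling of F2 with methanol (Pd2(dba)3, tBuBrettPhos, Cs2CO3, toluene, 70 °C) then comes back to the route at 6.

Step 3 could over-cleave the deoxybenzoin or let its enolate autoxidise in hot alkali. The fallback sets out from 6. Conjugate reduction with LiBH(s-Bu)3, THF, −78 °C leaves the chromene alkene untouched and gives racemic 5-methoxy-7-(4-methoxyphenyl)-2,2-dimethyl-7,8-dihydro-2H,6H-pyrano[3,2-g]chromen-6-one F3. Dilute K2CO3 in aqueous MeOH at 40 °C under N2 opens F3 by β-elimination of the phenoxide; hydroxide adds to the α-methylene ketone and retro-aldol loss of formaldehyde follows. This is the reverse of the usual isoflavanone synthesis from a deoxybenzoin and formaldehyde, and it comes back to the route at 7 under much milder base.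

**Further compounds**
F1 | step 1 | 6-iodobiochanin A; 5,7-dihydroxy-6-iodo-3-(4-methoxyphenyl)-4H-chromen-4-one | COc1ccc(cc1)C1=COc2cc(O)c(I)c(O)c2C1=O
F2 | step 2 | 7-(4-methoxyphenyl)-2,2-dimethyl-6-oxo-2H,6H-pyrano[3,2-g]chromen-5-yl trifluoromethanesulfonate | COc1ccc(cc1)C1=COc2cc3OC(C)(C)C=Cc3c(OS(=O)(=O)C(F)(F)F)c2C1=O
F3 | step 3 | racemic 5-methoxy-7-(4-methoxyphenyl)-2,2-dimethyl-7,8-dihydro-2H,6H-pyrano[3,2-g]chromen-6-one | COc1ccc(cc1)C1COc2cc3OC(C)(C)C=Cc3c(OC)c2C1=O
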